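Readings and results are simulated for substances that don't exist; the scatter is artificial.

Take the smaller charge first: in the flask Q stands at 1.47 M against X at 2.1 M.

- elm: X 1.4 M; Q 1.47 M; run made earlier
- flask: X 2.1 M; Q 1.47 M; time 40 h

elm run (percent of the X charged)

| time / h | Z / % | J / % |
|---|---|---|
| 5.00 | 7 | 17 |
| 10.0 | 25 | 24 |
| 15.0 | 42 | 25 |
| 20.0 | 54 | 31 |
| 25.0 | 71 | 29 |
| 30.0 | 87 | 15 |

(each reading ± 2 percentage points)

- the Z standing at 40 h, as a percentage of the X charged
- concentration of J in solution at 40 h, in percent of saturation

- solid, in amounts per volume of the solution: X, Q
- the analysis behind the earlier runs scatters by 2 percentage points, standard deviation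
- at the start none of X is in solution
- at the start none of Q is in solution
- J means what is dissolved; the solid is not counted in it
- J is what X becomes in solution

Build the flask one process at a time, and begin with the main step. Suppose one Q goes into each Z, which makes Q the limiting reagent. Z in the flask then stops at C = 70.0% of the X charged, C being the Q charged over the X charged.

Now add the pace. In the elm run Z climbs from 25% at 10.0 h to 87% at 30.0 h, which reads as 0.0434 M h⁻¹. Assume that pace carries over. The flask then needs 33.9 h to use its Q, less than the 40 h asked, so I commit to Z at C at that time.

Last, add the remainder and reckon that by itself. What does not become Z is 30.0% of the X, or 0.630 M. The highest J read in the elm run is 0.434 M, less than that. But that J was read under way, so it is a floor for saturation and no more, and I leave the percent of saturation open.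

The forecast gives 68% and 97%, holding that “J should sit at or near saturation”. The flask gives 70.0% and 77.7%.

    X ⇌ J, rate k1*(cs1 - [J]) while solid is left; crystals form when [J] > cs1 (solubility = 0.750 M, k = 0.140 h⁻¹)
    Q ⇌ E, rate k2*(cs2 - [E]) while solid is left; crystals form when [E] > cs2 (solubility = 0.740 M, k = 0.0610 h⁻¹)
    J + E → Z (k = 2.60 M⁻¹ h⁻¹)

The flask stands on C, with Q at 0% of its charge at 40.0 h. C serves a second flask too: with 0.88 M of Q and the rest as in the flask, it reckons 41.9%, and that flask stands at 41.9% at 40 h. Is this flask at rest? Not quite. Leave it until 400 h: Z stays at 70.0%, but X goes from 2.25% at 40 h to 0%, and J climbs to 30.0%. Reckon that correction against the saturation of J, 0.75 M: the X adds 6.3 percentage points, so J stands at 84.0% of saturation at 400 h.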